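**Plan**
1. Retrosynthesis: the C3 stereocentre is flattened to the isoflavone (C2=C3); the C8 prenyl is traced back to a C8 allyl (cross-metathesis) and then to an O7 allyl ether (Claisen); the dimethyldihydropyran ring on ring B is cut at two bonds at once, O–CMe2 and ArCH2–CH2 (retro oxa-Diels–Alder to an ortho-quinone methide plus isobutene); the benzylic CH2 goes back to formaldehyde, leaving daidzein.
2. Forward: rings A, C and B come intact from daidzein; O7-allylation and ortho-hydroxymethylation of ring B follow, and the dimethyldihydropyran ring (ring D) is then closed as the last ring. After that only substituents and oxidation levels change.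
3. Enabling feature: ring B is a para-substituted phenol with two equivalent ortho carbons; O4'–C4'–C3' plus one exocyclic CH2 form a latent 1-oxadiene, and the CMe2 carbon next to oxygen in ring D is the substituted end of a 1,1-disubstituted alkene.
4. Stereochemistry: the single stereocentre (C3, R) is set after all thermal steps by asymmetric transfer hydrogenation with dynamic kinetic resolution, giving the (3R,4R)-cis alcohol; C4 is then re-oxidised and O7 desilylated under non-enolising conditions.

Key step: step 3

Assumption: daidzein (7,4'-dihydroxyisoflavone) is taken as a commercial starting material; the target SMILES corresponds to the (3R) configuration.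

**Step 1**
Reactants: 1 daidzein; 2 allyl bromide
Product: 3 7-(allyloxy)-3-(4-hydroxyphenyl)-4H-chromen-4-one
Conditions: K2CO3 (1.05 equiv), allyl bromide (1.05 equiv), DMF, rt
Reagents that add atoms: allyl bromide 2 (C=CCBr)
Why: Williamson etherification; the 7-OH is a vinylogous carboxylic acid conjugated with the C4 carbonyl and is markedly more acidic than the 4'-OH, so one equivalent of weak base should form and alkylate only the 7-phenoxide.

**Step 2**
Reactants: 3 7-(allyloxy)-3-(4-hydroxyphenyl)-4H-chromen-4-one; 4 paraformaldehyde; 5 phenylboronic acid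
Product: 7 7-(allyloxy)-3-[4-hydroxy-3-(hydroxymethyl)phenyl]-4H-chromen-4-one, via benzodioxaborin 6 (not isolated)
Conditions: PhB(OH)2 (1.2 equiv), (CH2O)n (4 equiv), EtCO2H (cat.), toluene, reflux, Dean–Stark; then 30% aq. H2O2, THF, 0 °C to rt
Reagents that add atoms: paraformaldehyde 4 (C=O)
Why: Boronate-templated ortho-specific hydroxymethylation of a phenol (Nagata-type): the aryl boronate delivers formaldehyde to the ortho carbon, the two ortho positions of ring B are equivalent, the cyclic boronate 6 caps the phenol against a second hydroxymethylation, and oxidative cleavage of the boron unit should release the salicyl alcohol.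

**Step 3**
Reactants: 7 7-(allyloxy)-3-[4-hydroxy-3-(hydroxymethyl)phenyl]-4H-chromen-4-one; 8 isobutene (2-methylpropene)
Product: 10 7-(allyloxy)-3-(2,2-dimethylchroman-6-yl)-4H-chromen-4-one, via ortho-quinone methide 9 (not isolated)
Conditions: isobutene (condensed, ca. 100 equiv), toluene (0.02 M), sealed stainless-steel autoclave, 170 °C
Reagents that add atoms: isobutene 8 (CC(C)=C)
Why: Heating dehydrates the o-hydroxybenzyl alcohol of 7 (1,4-elimination of water through a hydrogen-bonded six-membered transition state) to ortho-quinone methide 9, a 1-oxadiene (O=C4'–C3'=CH2) that regains the aromaticity of ring B when it reacts. Isobutene traps 9 in an inverse-electron-demand oxa-Diels–Alder reaction that forms the ArCH2–CH2 and O–CMe2 bonds in one concerted, asynchronous event; the closest known reaction type is the thermal chroman synthesis from salicyl alcohols and simple alkenes. Ring D is closed by an intermolecular [4+2] cycloaddition (the 4π oxadiene of ring B plus the 2π alkene), not by a tethered cyclisation. No stereocentre is created, because the new sp3 carbon next to oxygen carries two methyl groups and the isoflavone is still flat. The regiochemistry needed (2,2- and not 3,3-dimethyl) is secured by polarisation: the electrophilic exocyclic CH2 of 9 bonds to the unsubstituted CH2 of isobutene while the developing positive charge sits on the tertiary carbon that bonds to oxygen. The chemoselectivity needed is secured by high dilution and a large excess of the 1,1-disubstituted alkene (against self-condensation of 9 with phenolic rings and against the less nucleophilic monosubstituted allyl ether), by the electron-poor character of C2=C3 of the isoflavone (mismatched for this polarity), and by a temperature below that at which the allyl aryl ether rearranges at a useful rate, any rearranged material converging on 12 in step 4.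

**Step 4**
Reactants: 10 7-(allyloxy)-3-(2,2-dimethylchroman-6-yl)-4H-chromen-4-one
Product: 12 8-allyl-3-(2,2-dimethylchroman-6-yl)-7-hydroxy-4H-chromen-4-one, via dienone 11 (not isolated)
Conditions: N,N-diethylaniline, 205 °C, Ar
Reagents that add atoms: none
Why: Aromatic Claisen rearrangement ([3,3]-sigmatropic shift, then tautomerisation of dienone 11); in 7-allyloxychromones the C7–C8 bond has more double-bond character than C6–C7 because of the fused pyranone, so migration should go to C8.

**Step 5**
Reactants: 12 8-allyl-3-(2,2-dimethylchroman-6-yl)-7-hydroxy-4H-chromen-4-one; 13 2-methylbut-2-ene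
Product: 14 3-(2,2-dimethylchroman-6-yl)-7-hydroxy-8-(3-methylbut-2-en-1-yl)-4H-chromen-4-one
Conditions: second-generation Grubbs catalyst RuCl2(=CHPh)(PCy3)(H2IMes) (5 mol%), 2-methylbut-2-ene/CH2Cl2 (1:3), 40 °C, sealed tube
Reagents that add atoms: 2-methylbut-2-ene 13 (CC=C(C)C)
Why: Olefin cross-metathesis of the terminal allyl group with an excess of the trisubstituted alkene transfers an isopropylidene unit and should give the prenyl group, while the electron-poor trisubstituted C2=C3 of the isoflavone and the free phenol are tolerated.

**Step 6**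
Reactants: 14 3-(2,2-dimethylchroman-6-yl)-7-hydroxy-8-(3-methylbut-2-en-1-yl)-4H-chromen-4-one; 15 chlorotriisopropylsilane
Product: 16 3-(2,2-dimethylchroman-6-yl)-8-(3-methylbut-2-en-1-yl)-7-[(triisopropylsilyl)oxy]-4H-chromen-4-one
Conditions: i-Pr3SiCl (1.3 equiv), imidazole (2.5 equiv), DMF, 40 °C
Reagents that add atoms: chlorotriisopropylsilane 15 (CC(C)[Si](Cl)(C(C)C)C(C)C)
Why: Silylation of the phenol; capping O7 keeps the C4 carbonyl electrophilic in the transfer hydrogenation, shields the phenol from the periodinane, and can be undone at the end by buffered fluoride without base.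

**Step 7**
Reactants: 16 3-(2,2-dimethylchroman-6-yl)-8-(3-methylbut-2-en-1-yl)-7-[(triisopropylsilyl)oxy]-4H-chromen-4-one
Product: 18 (3R,4R)-3-(2,2-dimethylchroman-6-yl)-8-(3-methylbut-2-en-1-yl)-7-[(triisopropylsilyl)oxy]chroman-4-ol, via racemic isoflavanone 17 (not isolated)
Conditions: RuCl[(R,R)-TsDPEN](p-cymene) (3 mol%), HCO2H/Et3N (5:2), EtOAc, 40 °C
Reagents that add atoms: none
Why: Noyori–Ikariya asymmetric transfer hydrogenation with dynamic kinetic resolution: the ruthenium hydride first reduces the conjugated C2=C3 bond to isoflavanone 17, whose C3 epimerises rapidly through the enol in the amine-containing medium, and the (R,R)-catalyst then reduces the C4 carbonyl of the (3R)-enantiomer faster, with hydride delivered anti to the 3-aryl group and the C4 sense following the aryl ketone model, which should give the cis-(3R,4R) alcohol and leave the isolated prenyl olefin untouched.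

**Step 8**
Reactants: 18 (3R,4R)-3-(2,2-dimethylchroman-6-yl)-8-(3-methylbut-2-en-1-yl)-7-[(triisopropylsilyl)oxy]chroman-4-ol
Product: 19 (3R)-3-(2,2-dimethylchroman-6-yl)-8-(3-methylbut-2-en-1-yl)-7-[(triisopropylsilyl)oxy]chroman-4-one
Conditions: Dess–Martin periodinane (1.3 equiv), CH2Cl2, 0 °C; quench aq. Na2S2O3, pH 7 phosphate buffer
Reagents that add atoms: none
Why: Dess–Martin oxidation of the secondary benzylic alcohol under cold, base-free conditions; C3 is not a reacting centre and its priorities are unchanged, so the (3R) configuration should be carried into the ketone, and the prenyl group and silyl ether are inert.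

**Step 9**
Reactants: 19 (3R)-3-(2,2-dimethylchroman-6-yl)-8-(3-methylbut-2-en-1-yl)-7-[(triisopropylsilyl)oxy]chroman-4-one
Product: 20 (3R)-3-(2,2-dimethylchroman-6-yl)-7-hydroxy-8-(3-methylbut-2-en-1-yl)chroman-4-one
Conditions: Bu4NF (1.2 equiv), AcOH (1.5 equiv), THF, 0 °C; work-up aq. NH4Cl
Reagents that add atoms: none
Why: Fluoride cleavage of an aryl silyl ether whose phenoxide leaving group is stabilised by the para carbonyl; the acetic acid buffer keeps the medium free of basic fluoride and phenoxide so that C3–H should not enolise, and without strong acid the prenyl group should not cyclise onto O7.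

**Compound list**
1 | daidzein, 7-hydroxy-3-(4-hydroxyphenyl)-4H-chromen-4-one | O=c1c(-c2ccc(O)cc2)coc2cc(O)ccc12 | starting material
2 | allyl bromide | C=CCBr | starting material
3 | 7-(allyloxy)-3-(4-hydroxyphenyl)-4H-chromen-4-one | O=c1c(-c2ccc(O)cc2)coc2cc(OCC=C)ccc12 | intermediate
4 | paraformaldehyde (formaldehyde source) | C=O | starting material
5 | phenylboronic acid | OB(O)c1ccccc1 | starting material
6 | 7-(allyloxy)-3-(2-phenyl-4H-1,3,2-benzodioxaborinin-6-yl)-4H-chromen-4-one | O=c1c(-c2ccc3OB(c4ccccc4)OCc3c2)coc2cc(OCC=C)ccc12 | intermediate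
7 | 7-(allyloxy)-3-[4-hydroxy-3-(hydroxymethyl)phenyl]-4H-chromen-4-one | O=c1c(-c2ccc(O)c(CO)c2)coc2cc(OCC=C)ccc12 | intermediate
8 | isobutene (2-methylpropene) | CC(C)=C | starting material
9 | 7-(allyloxy)-3-(3-methylidene-4-oxocyclohexa-1,5-dien-1-yl)-4H-chromen-4-one (ortho-quinone methide) | O=c1c(C2=CC(=C)C(=O)C=C2)coc2cc(OCC=C)ccc12 | intermediate
10 | 7-(allyloxy)-3-(2,2-dimethylchroman-6-yl)-4H-chromen-4-one | O=c1c(-c2ccc3OC(C)(C)CCc3c2)coc2cc(OCC=C)ccc12 | intermediate
11 | 8-allyl-3-(2,2-dimethylchroman-6-yl)-8H-chromene-4,7-dione (Claisen dienone) | C=CCC1C(=O)C=CC2=C1OC=C(c1ccc3OC(C)(C)CCc3c1)C2=O | intermediate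
12 | 8-allyl-3-(2,2-dimethylchroman-6-yl)-7-hydroxy-4H-chromen-4-one | O=c1c(-c2ccc3OC(C)(C)CCc3c2)coc2c(CC=C)c(O)ccc12 | intermediate
13 | 2-methylbut-2-ene | CC=C(C)C | starting material
14 | 3-(2,2-dimethylchroman-6-yl)-7-hydroxy-8-(3-methylbut-2-en-1-yl)-4H-chromen-4-one | O=c1c(-c2ccc3OC(C)(C)CCc3c2)coc2c(CC=C(C)C)c(O)ccc12 | intermediate
15 | chlorotriisopropylsilane | CC(C)[Si](Cl)(C(C)C)C(C)C | starting material
16 | 3-(2,2-dimethylchroman-6-yl)-8-(3-methylbut-2-en-1-yl)-7-[(triisopropylsilyl)oxy]-4H-chromen-4-one | O=c1c(-c2ccc3OC(C)(C)CCc3c2)coc2c(CC=C(C)C)c(O[Si](C(C)C)(C(C)C)C(C)C)ccc12 | intermediate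
17 | racemic 3-(2,2-dimethylchroman-6-yl)-8-(3-methylbut-2-en-1-yl)-7-[(triisopropylsilyl)oxy]chroman-4-one | CC(C)=CCc1c(O[Si](C(C)C)(C(C)C)C(C)C)ccc2c1OCC(c1ccc3OC(C)(C)CCc3c1)C2=O | intermediate
18 | (3R,4R)-3-(2,2-dimethylchroman-6-yl)-8-(3-methylbut-2-en-1-yl)-7-[(triisopropylsilyl)oxy]chroman-4-ol (3,4-cis) | O[C@@H]1[C@H](c2ccc3OC(C)(C)CCc3c2)COc2c(CC=C(C)C)c(O[Si](C(C)C)(C(C)C)C(C)C)ccc12 | intermediate
19 | (3R)-3-(2,2-dimethylchroman-6-yl)-8-(3-methylbut-2-en-1-yl)-7-[(triisopropylsilyl)oxy]chroman-4-one | CC(C)=CCc1c(O[Si](C(C)C)(C(C)C)C(C)C)ccc2c1OC[C@@H](c1ccc3OC(C)(C)CCc3c1)C2=O | intermediate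
20 | (3R)-3-(2,2-dimethylchroman-6-yl)-7-hydroxy-8-(3-methylbut-2-en-1-yl)chroman-4-one (CNP0139927.1) | CC(C)=CCc1c(O)ccc2c1OC[C@@H](c1ccc3OC(C)(C)CCc3c1)C2=O | target

**Totals**
Total step count: 9. Longest linear sequence: 9 steps (from daidzein 1).

**Steps most likely to fail**

Step 3. The ortho-quinone methide may be consumed by self-condensation with phenolic rings faster than the unactivated alkene intercepts it, and the allyl ether may begin to rearrange at the temperature needed to form it. The fallback sets out from 3 and avoids the quinone methide. Lewis-acid-catalysed annulation with isoprene (Bi(OTf)3 cat., 1,2-dichloroethane, 40 °C) should first prenylate the free ortho position of ring B by Friedel–Crafts alkylation, giving 7-(allyloxy)-3-[4-hydroxy-3-(3-methylbut-2-en-1-yl)phenyl]-4H-chromen-4-one F1. In the same flask F1 should then close ring D by Markovnikov hydroalkoxylation of the prenyl olefin by the phenol, coming back to the route at 10.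

Step 7. Conjugate reduction of the electron-rich, hindered isoflavone by the ruthenium hydride may be sluggish, or epimerisation at C3 may be too slow relative to carbonyl reduction, so that the dynamic kinetic resolution is incomplete. The later re-oxidation is a second exposure of the labile C3–H. The fallback sets out from 16 and sets C3 by enantioselective protonation. Conjugate reduction with LiBH(s-Bu)3 (THF, −78 °C) and trapping of the enolate with Me3SiCl should give the silyl enol ether triisopropyl{[3-(2,2-dimethylchroman-6-yl)-8-(3-methylbut-2-en-1-yl)-4-(trimethylsilyloxy)-2H-chromen-7-yl]oxy}silane F2. Catalytic enantioselective protonation of F2 with a chiral BINOL-derived N-triflyl thiophosphoramide and phenol as the stoichiometric proton source (toluene, 0 °C) should give the ketone directly. The catalyst enantiomer would be chosen by correlation with material from step 8. This fallback comes back to the route at 19 and bypasses 18 and the oxidation.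

Step 2. Boronate formation and the templated electrophilic substitution may stall on a sparingly soluble phenol that is deactivated by the para enone. The fallback sets out from 3 and replaces the hydroxymethylation by formylation and reduction. Magnesium-phenoxide-directed ortho-formylation (MgCl2, Et3N, (CH2O)n, MeCN, reflux) should give 5-[7-(allyloxy)-4-oxo-4H-chromen-3-yl]-2-hydroxybenzaldehyde F3. Reduction of the aldehyde of F3 with NaBH4 (MeOH/THF, 0 °C, short contact to spare the isoflavone) comes back to the route at 7.

**Further compounds**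
F1 | step 3 | 7-(allyloxy)-3-[4-hydroxy-3-(3-methylbut-2-en-1-yl)phenyl]-4H-chromen-4-one | O=c1c(-c2ccc(O)c(CC=C(C)C)c2)coc2cc(OCC=C)ccc12
F2 | step 7 | triisopropyl{[3-(2,2-dimethylchroman-6-yl)-8-(3-methylbut-2-en-1-yl)-4-(trimethylsilyloxy)-2H-chromen-7-yl]oxy}silane | CC(C)=CCc1c(O[Si](C(C)C)(C(C)C)C(C)C)ccc2c1OCC(c1ccc3OC(C)(C)CCc3c1)=C2O[Si](C)(C)C
F3 | step 2 | 5-[7-(allyloxy)-4-oxo-4H-chromen-3-yl]-2-hydroxybenzaldehyde | O=Cc1cc(ccc1O)-c1coc2cc(OCC=C)ccc2c1=O
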